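## Structural features

The target is a flavone: a 4H-chromen-4-one in which benzo ring A and pyranone ring C share C4a–C8a, with C2 bonded to C1' of ring B, a phenyl ring carrying OMe at C2' and a catechol at C4'/C5'; C3 carries OMe beside the C4 carbonyl. Ring A is fully substituted: C5–OH, C6–OMe, C7–OH and C8–OMe lie between C4a and C8a, so five neighbouring ring carbons bear oxygen, alternately free and methylated, and C4a is the only ring A carbon without oxygen. There is no stereocentre and no stable axis (C2–C1' has one ortho substituent on ring B and rotates freely), so the difficulty is constitutional: five differentiated oxygens on one benzene ring, and four methyl ethers kept apart from four free hydroxyls. The catechol and the electron-rich ring A are oxidised by air in base, and the methyl ethers at C3, C6 and C8 sit beside chelating oxygens, which makes late selective demethylation or methylation unattractive. Read along C2–C3–C4–C4a–C5–C6–C7–C8–C8a, rings C and A are a nine-carbon poly-β-carbonyl chain: C2, C4, C5, C7 and C8a are at the carbonyl oxidation level, C3, C6 and C8 each carry OMe, and C4a alone is a plain methylene. The key step exploits this: C4a is the only carbon of such a chain whose ring closure (onto C8a) can end in a benzene ring. The acylphloroglucinol ring A so formed has a local mirror plane through C4a and C7, so either hydroxyl ortho to the acyl group closes ring C onto C2 to the same flavone.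

## Logic of the disconnections

21 ⇒ 20. Cut: the two O–CH2Ph bonds at O4' and O5'. The catechol is the most oxidisable part of 21 and is released last, by neutral hydrogenolysis that leaves the methyl ethers alone. The gain is small. The demand is that the tetrasubstituted C2=C3 bond and the C4 carbonyl are not reduced.

20 ⇒ 18 (key disconnection). Cut: O1–C2 of ring C and C4a–C8a of ring A. Both rings open at once to an acyclic tetraoxo ester in which every carbon from C2 to C8a already carries its final oxygen substituent. In one sentence: 18 is folded by one Claisen condensation and one cyclodehydration into rings A and C of 20. This does not describe the usual flavone synthesis, which starts from a finished benzene ring A and closes only ring C. Gain: two rings and the whole oxygen pattern of ring A are traded for a linear chain whose pattern is fixed by the choice of building blocks. Demand: the chain must fold only by C-acylation from C4a to C8a, under base that spares the polyketone, and 19 must be cyclised without contact with air.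

18 ⇒ 8 + 16. Cut: C2–C3. This separates ring B, with the future C2 as an acyl carbon, from the methoxylated chain; 16 has no acidic hydrogen that could quench a polyanion. Gain: convergence into two pieces of similar size. Demand: fourfold deprotonation of 8 (to 17) so that the terminal methoxy-bearing carbon C3 is the most nucleophilic site, and an acyl transfer that stops at the ketone.

8 ⇒ 5 + 6. Cut: C4–C4a. The terminal methyl group of 5 is the future C4a; 6 brings in C4, C3 and the C3 methoxy group. Demand: threefold deprotonation of 5 (to 7) with reaction at the terminal carbon only.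

5 ⇒ 2 + 3. Cut: C5–C6. The γ-carbon of 2 is the future C6 with its methoxy group in place; 3 supplies C5 and C4a. Demand: dianion formation (4) and acylation at the γ-carbon, not at oxygen or at C8.

2 ⇒ 1 + 1. Cut: C7–C8. Two molecules of one ester supply C6, C7, C8 and C8a with both ring A methoxy groups. Nothing needs differentiating later: the oxygens of C5, C7 and C8a arrive as carbonyls, those of C6 and C8 as methyl ethers. Demand: a clean self-condensation.

16 ⇒ 13 + 14. Cut: C1'–C2. The future C2 comes from the carbonyl carbon of 14, taken up by 15. Demand: halogen–lithium exchange faster than attack on the benzyl ethers, and a single acyl transfer.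

13 ⇒ 12. Cut: C1'–Br. Bromination ortho to the methoxy group and para to a benzyloxy group marks C1'. Demand: regioselective monobromination.

12 ⇒ 11. Cut: O–CH3 at O2'. Demand: O-alkylation only.

11 ⇒ 9. Cut: the aryl C–O bond of 11, traced back to the aryl–CHO bond of 9 through 10. This gives the 1,2,4-trioxygenated ring B with the oxygen to be methylated distinguished from the two benzylated ones. Demand: aryl rather than hydride migration.

## Other disconnections considered

Alternative 1: the route that comes to mind first. Cut C2–C3 (as the alkene of a chalcone) and O1–C2, with the C3 oxygen added by oxidation.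
- Forward: Claisen–Schmidt condensation of ring A acetophenone A1 with ring B aldehyde A2 to chalcone A3, Algar–Flynn–Oyamada oxidation to flavonol A4, 3-O-methylation, hydrogenolysis.
- Against: the five differentiated oxygens of ring A are untouched by the key step and are pushed into A1, whose preparation from a benzene derivative needs roughly one operation per oxygen.
- Against: 2'-hydroxychalcones with a second ortho oxygen substituent, as in A3, are expected to close at the α-carbon under alkaline peroxide and give aurones.
- Against: the C3 oxygen and its methyl group cost two further operations, whereas the chosen chain carries them from the start.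

Alternative 2: ring C closed at carbon, C4–C4a, in place of O1–C2.
- Forward: intramolecular Friedel–Crafts acylation of aryl enol ether acid A6 onto the only free position of its pentaoxygenated aryloxy ring, A6 being built from phenol A5.
- For: the regiochemistry is unambiguous.
- Against: A5 again holds the whole ring A problem.
- Against: A6 is a tetrasubstituted, fully heteroatom-substituted acrylic acid. Its O1–C2 bond would need vinylic substitution at a hindered carbon with control of alkene geometry, since only the isomer with the carboxyl cis to the aryloxy group can close.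
- Against: the acid activation needed for acylation endangers four benzyl ethers and the enol ether.

Alternative 3: C4a and C8a functionalised together through an aryne.
- Forward: the aryne released from silyl triflate A7 takes up propiolic acid A8. The carboxylate oxygen adds to one aryne carbon, the aryl anion takes over the acyl group, and the ortho-hydroxyaryl ynone cyclises to flavone A9.
- Against: the aryne is flanked by a benzyloxy group on one side and a methoxy group on the other. Their inductive effects, which normally steer a nucleophile to the carbon remote from an alkoxy group, cancel, so A9 and its ring A regioisomer are expected together.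
- Against: A9 lacks the C3 oxygen, and A7 is a hexasubstituted benzene harder to make than A1.

Key step: step 9

Remark on the chemistry: 2, 5, 8 and 18 are keto–enol mixtures and epimer mixtures at their methoxy-bearing carbons, which is immaterial because each of these carbons becomes sp2 in 20. Chain atoms are named by flavone numbers with the ester carbon called C8a; calling it C5 describes the same compounds because ring A of 19 is symmetric.

## Route

Step 1
Reactants: 1 methyl 2-methoxyacetate (two molecules)
Product: 2 methyl 2,4-dimethoxy-3-oxobutanoate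
Conditions: NaH (0.55 equiv), THF, reflux; then 1 M HCl, 0 °C
Reagents that add atoms: none
Why: Claisen self-condensation; the enolate of one ester acylates a second molecule (C7–C8) and the equilibrium is pulled over by deprotonation of the β-keto ester formed.

Step 2
Reactants: 2 methyl 2,4-dimethoxy-3-oxobutanoate; 3 N-methoxy-N-methylacetamide
Product: 5 methyl 2,4-dimethoxy-3,5-dioxohexanoate, via dilithium dienolate 4 (not isolated)
Conditions: LiN(iPr)2 (2.2 equiv), THF, −78 → 0 °C; then 3, −78 → 0 °C; 1 M HCl
Reagents that add atoms: none
Why: γ-Acylation of a β-keto ester dianion; the second deprotonation occurs at the methoxymethyl carbon, and this more basic terminus attacks the N-methoxy-N-methylamide (C5–C6). The chelated tetrahedral adduct releases the acidic diketo ester only on quench, so no dianion is consumed by proton transfer.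

Step 3
Reactants: 5 methyl 2,4-dimethoxy-3,5-dioxohexanoate; 6 N,2-dimethoxy-N-methylacetamide
Product: 8 methyl 2,4,8-trimethoxy-3,5,7-trioxooctanoate, via trilithium trienolate 7 (not isolated)
Conditions: LiN(iPr)2 (3.3 equiv), THF, −78 → 0 °C; then 6, −78 → 0 °C; cold 1 M HCl
Reagents that add atoms: none
Why: Terminal acylation of a 3,5-dioxo ester trianion (polyanion acylation); the last-formed carbanion at the methyl terminus is the most nucleophilic site and adds to the N-methoxy-N-methylamide (C4–C4a), whose adduct holds until quench.

Step 4
Reactants: 9 3,4-bis(benzyloxy)benzaldehyde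
Product: 11 3,4-bis(benzyloxy)phenol, via aryl formate 10 (not isolated)
Conditions: mCPBA, CH2Cl2, 0 °C → rt; then K2CO3 (cat.), MeOH, rt
Reagents that add atoms: 3-chloroperoxybenzoic acid (mCPBA), OOC(=O)c1cccc(Cl)c1
Why: Baeyer–Villiger oxidation of an electron-rich benzaldehyde, in which the aryl group migrates to oxygen, followed by methanolysis of the formate.

Step 5
Reactants: 11 3,4-bis(benzyloxy)phenol
Product: 12 1,2-bis(benzyloxy)-4-methoxybenzene
Conditions: MeI, K2CO3, acetone, reflux
Reagents that add atoms: iodomethane, CI
Why: Williamson ether synthesis on the only free phenol.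

Step 6
Reactants: 12 1,2-bis(benzyloxy)-4-methoxybenzene
Product: 13 1,2-bis(benzyloxy)-4-bromo-5-methoxybenzene
Conditions: NBS, MeCN, 0 °C
Reagents that add atoms: N-bromosuccinimide, O=C1CCC(=O)N1Br
Why: Electrophilic aromatic bromination; the position ortho to OMe and para to a benzyloxy group is the most activated and least hindered, as in 1,2,4-trialkoxybenzenes generally.

Step 7
Reactants: 13 1,2-bis(benzyloxy)-4-bromo-5-methoxybenzene; 14 N-methoxy-N-methylcarbamoyl chloride
Product: 16 4,5-bis(benzyloxy)-N,2-dimethoxy-N-methylbenzamide, via aryllithium 15 (not isolated)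
Conditions: n-BuLi, THF, −78 °C; then 14, −78 °C → rt
Reagents that add atoms: none
Why: Bromine–lithium exchange, fast at −78 °C relative to benzylic deprotonation, then acyl substitution at the carbamoyl chloride; the N-methoxy-N-methylamide formed does not take up a second aryllithium.

Step 8
Reactants: 8 methyl 2,4,8-trimethoxy-3,5,7-trioxooctanoate; 16 4,5-bis(benzyloxy)-N,2-dimethoxy-N-methylbenzamide
Product: 18 methyl 9-[4,5-bis(benzyloxy)-2-methoxyphenyl]-2,4,8-trimethoxy-3,5,7,9-tetraoxononanoate, via tetralithium tetraenolate 17 (not isolated)
Conditions: LiN(iPr)2 (4.4 equiv), THF, −78 → 0 °C; then 16, −78 °C → rt; cold 1 M HCl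
Reagents that add atoms: none
Why: Terminal aroylation of a triketo ester tetraanion (polyanion acylation); the fourth deprotonation can only occur at the terminal methoxymethyl carbon, which then adds to the N-methoxy-N-methylamide, assisted by chelation to its ortho methoxy group (C2–C3). The adduct collapses to the ketone only on quench.

Step 9
Reactants: 18 methyl 9-[4,5-bis(benzyloxy)-2-methoxyphenyl]-2,4,8-trimethoxy-3,5,7,9-tetraoxononanoate
Product: 20 2-[4,5-bis(benzyloxy)-2-methoxyphenyl]-5,7-dihydroxy-3,6,8-trimethoxy-4H-chromen-4-one, via acylphloroglucinol diketone 19 (not isolated)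
Conditions: NaOMe (5 equiv), MeOH, 0 °C → rt, argon; then HCl in MeOH to pH 1, 50 °C
Reagents that add atoms: none
Why: Methoxide converts 18 into its polyenolate; the carbanion at C4a, the only methylene flanked by two ketones, attacks the ester carbon C8a in a six-membered exo-trig Claisen (Dieckmann-type) closure, methoxide leaves, and the 2-acylcyclohexane-1,3,5-trione tautomerises irreversibly to phloroglucinol 19. The closest known reaction type is the base-induced Claisen cyclisation of 3,5,7-trioxoalkanoates to acylphloroglucinols, the laboratory counterpart of the chalcone synthase folding. The selectivity needed is C-acylation through C4a and no other fold; the substrate secures it because every other six-membered closure (C8 onto C4, C6 onto C2, C3 onto C7) would put into the ring a methoxy-bearing carbon with no hydrogen left, so those aldol products cannot dehydrate to an arene and revert, and O-acylation to a 2-pyranone is reopened by methoxide in methanol, leaving the aromatic Claisen product as the only sink. The α-methoxy group at C8 raises the electrophilicity of the ester whenever C8 is not deprotonated, and the aryl ketone C2, electron-rich, ortho-substituted and tied into the C3 enolate, is the poorest electrophile of the chain. On acidification the hydroxyl on C8a adds to the C2 carbonyl (six-membered exo-trig hemiketal) and water is lost to give pyranone ring C; the two ortho hydroxyls of 19 are related by the mirror plane through C4a and C7, so a single flavone can form and the hydroxyl left over is the chelated 5-OH. No stereocentre is created: the epimeric methoxy-bearing carbons of 18 all become sp2.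

Step 10
Reactants: 20 2-[4,5-bis(benzyloxy)-2-methoxyphenyl]-5,7-dihydroxy-3,6,8-trimethoxy-4H-chromen-4-one
Product: 21 5,7,4',5'-tetrahydroxy-3,6,8,2'-tetramethoxyflavone
Conditions: H2 (1 atm), Pd/C (10%), EtOAc–MeOH, rt
Reagents that add atoms: none
Why: Hydrogenolysis of the two benzyl aryl ethers; the tetrasubstituted, vinylogous-ester C2=C3 bond and the methyl ethers are inert under these neutral conditions.

## Compound list

1 | methyl 2-methoxyacetate | COCC(=O)OC | starting material
2 | methyl 2,4-dimethoxy-3-oxobutanoate | COCC(=O)C(OC)C(=O)OC | intermediate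
3 | N-methoxy-N-methylacetamide | CC(=O)N(C)OC | starting material
4 | dilithium dienolate of 2 | [Li+].[Li+].COC=C([O-])C(OC)=C([O-])OC | intermediate
5 | methyl 2,4-dimethoxy-3,5-dioxohexanoate | CC(=O)C(OC)C(=O)C(OC)C(=O)OC | intermediate
6 | N,2-dimethoxy-N-methylacetamide | COCC(=O)N(C)OC | starting material
7 | trilithium trienolate of 5 | [Li+].[Li+].[Li+].C=C([O-])C(OC)=C([O-])C(OC)=C([O-])OC | intermediate
8 | methyl 2,4,8-trimethoxy-3,5,7-trioxooctanoate | COCC(=O)CC(=O)C(OC)C(=O)C(OC)C(=O)OC | intermediate
9 | 3,4-bis(benzyloxy)benzaldehyde | O=Cc1ccc(OCc2ccccc2)c(OCc2ccccc2)c1 | starting material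
10 | 3,4-bis(benzyloxy)phenyl formate | O=COc1ccc(OCc2ccccc2)c(OCc2ccccc2)c1 | intermediate
11 | 3,4-bis(benzyloxy)phenol | Oc1ccc(OCc2ccccc2)c(OCc2ccccc2)c1 | intermediate
12 | 1,2-bis(benzyloxy)-4-methoxybenzene | COc1ccc(OCc2ccccc2)c(OCc2ccccc2)c1 | intermediate
13 | 1,2-bis(benzyloxy)-4-bromo-5-methoxybenzene | COc1cc(OCc2ccccc2)c(OCc2ccccc2)cc1Br | intermediate
14 | N-methoxy-N-methylcarbamoyl chloride | CON(C)C(=O)Cl | starting material
15 | [4,5-bis(benzyloxy)-2-methoxyphenyl]lithium | [Li]c1cc(OCc2ccccc2)c(OCc2ccccc2)cc1OC | intermediate
16 | 4,5-bis(benzyloxy)-N,2-dimethoxy-N-methylbenzamide | CON(C)C(=O)c1cc(OCc2ccccc2)c(OCc2ccccc2)cc1OC | intermediate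
17 | tetralithium tetraenolate of 8 | [Li+].[Li+].[Li+].[Li+].COC=C([O-])C=C([O-])C(OC)=C([O-])C(OC)=C([O-])OC | intermediate
18 | methyl 9-[4,5-bis(benzyloxy)-2-methoxyphenyl]-2,4,8-trimethoxy-3,5,7,9-tetraoxononanoate | COC(=O)C(OC)C(=O)C(OC)C(=O)CC(=O)C(OC)C(=O)c1cc(OCc2ccccc2)c(OCc2ccccc2)cc1OC | intermediate
19 | 1-[4,5-bis(benzyloxy)-2-methoxyphenyl]-2-methoxy-3-(2,4,6-trihydroxy-3,5-dimethoxyphenyl)propane-1,3-dione | COc1cc(OCc2ccccc2)c(OCc2ccccc2)cc1C(=O)C(OC)C(=O)c1c(O)c(OC)c(O)c(OC)c1O | intermediate
20 | 2-[4,5-bis(benzyloxy)-2-methoxyphenyl]-5,7-dihydroxy-3,6,8-trimethoxy-4H-chromen-4-one | COc1cc(OCc2ccccc2)c(OCc2ccccc2)cc1-c1oc2c(OC)c(O)c(OC)c(O)c2c(=O)c1OC | intermediate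
21 | 5,7,4',5'-tetrahydroxy-3,6,8,2'-tetramethoxyflavone (no stereocentre) | COc1cc(O)c(O)cc1-c1oc2c(OC)c(O)c(OC)c(O)c2c(=O)c1OC | target

## Step count and least certain steps

Total: 10 steps. Longest linear sequence: 7 steps (4, 5, 6, 7, 8, 9, 10); the other branch (1, 2, 3, 8, 9, 10) has 6.

**Step 9 (key step).**
- What may go wrong: O-acylation instead of C-acylation (the C5 enolate oxygen closing onto the ester to a 4-hydroxy-2-pyranone); methoxide-induced retro-Claisen fragmentation of the polyketone, especially loss of the aroyl group at C2–C3; aldol closure of C6 onto C2 followed by deacylative aromatisation; air oxidation of the electron-rich phenolate.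
- Why: the nucleophilic carbon C4a sits in a delocalised enolate and the ester is deactivated once C8 is deprotonated, so the desired closure may be slow compared with these leaks.
- Fallback, setting out from 13 and returning at 21: ring A is taken from a benzene derivative and ring C closed by classical acyl migration. Aryllithium 15, made from 13 as in step 7, is quenched with CO2 to 4,5-bis(benzyloxy)-2-methoxybenzoic acid F1, which oxalyl chloride converts into 4,5-bis(benzyloxy)-2-methoxybenzoyl chloride F2. Purchased 1,3,5-tris(benzyloxy)benzene is dibrominated with NBS to 1,3,5-tris(benzyloxy)-2,4-dibromobenzene F3. Copper-mediated methoxylation (NaOMe, CuBr, DMF–MeOH, 110 °C) gives 1,3,5-tris(benzyloxy)-2,4-dimethoxybenzene F4. Friedel–Crafts acylation at its only free position with methoxyacetyl chloride and BF3·OEt2, with chelation-assisted loss of one ortho benzyl group, gives 1-[2,4-bis(benzyloxy)-6-hydroxy-3,5-dimethoxyphenyl]-2-methoxyethan-1-one F5. O-Aroylation of F5 with F2 and Baker–Venkataraman acyl shift in one pot (K2CO3, pyridine, 80 °C), then H2SO4 in AcOH at 60 °C, should give 5,7-bis(benzyloxy)-2-[4,5-bis(benzyloxy)-2-methoxyphenyl]-3,6,8-trimethoxy-4H-chromen-4-one F6. Hydrogenolysis under the conditions of step 10 removes all four benzyl groups to give 21.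

**Step 8.**
- What may go wrong: incomplete fourth deprotonation, so that 16 meets a trianion unreactive at carbon; slow addition to the hindered, electron-rich amide; premature cyclisation of the polyanion on warming or of 18 to pyranones during the acidic quench.
- Fallback, setting out from 8 (with F1 and F2 of the preceding fallback, made from 13) and returning at 20: the chain is folded before ring B is attached. Under the first-stage conditions of step 9 (NaOMe, MeOH, argon), 8 should close by the same C4a-to-ester Claisen condensation to 1-(2,4,6-trihydroxy-3,5-dimethoxyphenyl)-2-methoxyethan-1-one F7. F1 and F2 are combined (pyridine, CH2Cl2) to 4,5-bis(benzyloxy)-2-methoxybenzoic anhydride F8. Allan–Robinson condensation of F7 with F8 and Et3N at 160 °C, then KOH in aqueous EtOH at reflux to cleave the O-aroyl esters, should give 20; either ortho hydroxyl of F7 leads to the same product.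

**Step 3.**
- What may go wrong: proton transfer from the α-methoxy amide 6 to the terminal carbanion; incomplete trianion formation with acylation at oxygen; cyclisation of 8 to pyranones during work-up.
- Fallback, setting out from 5 and returning at 20 through F7: ring A is closed from the shorter chain and the side chain added afterwards. 5 is cyclised by Claisen condensation of its terminal methyl group onto the ester (NaOMe, MeOH, sealed vessel, 150 °C, the forcing conditions known for 3,5-dioxohexanoates) to 2,4-dimethoxybenzene-1,3,5-triol F9. Houben–Hoesch acylation at its only free carbon with methoxyacetonitrile (ZnCl2, HCl, Et2O, 0 °C; then H2O, 90 °C) gives F7, which continues as in the fallback to step 8.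

**Step 2.**
- What may go wrong: attack of the amide base on the ester or self-condensation of the monoanion during the slow second deprotonation at the methoxy-bearing carbon; O-acylation.
- Fallback, setting out from 2 and returning at 5: the dianion is replaced by its neutral silyl equivalent. 2 is converted with Me3SiOTf and Et3N (Et2O, 0 °C) into 1,2,4-trimethoxy-1,3-bis(trimethylsilyloxy)buta-1,3-diene F10, which is acylated at its terminal carbon by acetyl chloride (CH2Cl2, −78 → 20 °C; aqueous work-up), the known γ-acylation of 1,3-bis(silyloxy)dienes, to give 5.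

## Further compounds

F1 | step 9 | 4,5-bis(benzyloxy)-2-methoxybenzoic acid | COc1cc(OCc2ccccc2)c(OCc2ccccc2)cc1C(=O)O
F2 | step 9 | 4,5-bis(benzyloxy)-2-methoxybenzoyl chloride | COc1cc(OCc2ccccc2)c(OCc2ccccc2)cc1C(=O)Cl
F3 | step 9 | 1,3,5-tris(benzyloxy)-2,4-dibromobenzene | Brc1c(OCc2ccccc2)cc(OCc2ccccc2)c(Br)c1OCc1ccccc1
F4 | step 9 | 1,3,5-tris(benzyloxy)-2,4-dimethoxybenzene | COc1c(OCc2ccccc2)cc(OCc2ccccc2)c(OC)c1OCc1ccccc1
F5 | step 9 | 1-[2,4-bis(benzyloxy)-6-hydroxy-3,5-dimethoxyphenyl]-2-methoxyethan-1-one | COCC(=O)c1c(O)c(OC)c(OCc2ccccc2)c(OC)c1OCc1ccccc1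
F6 | step 9 | 5,7-bis(benzyloxy)-2-[4,5-bis(benzyloxy)-2-methoxyphenyl]-3,6,8-trimethoxy-4H-chromen-4-one | COc1cc(OCc2ccccc2)c(OCc2ccccc2)cc1-c1oc2c(OC)c(OCc3ccccc3)c(OC)c(OCc3ccccc3)c2c(=O)c1OC
F7 | step 8 | 1-(2,4,6-trihydroxy-3,5-dimethoxyphenyl)-2-methoxyethan-1-one | COCC(=O)c1c(O)c(OC)c(O)c(OC)c1O
F8 | step 8 | 4,5-bis(benzyloxy)-2-methoxybenzoic anhydride | COc1cc(OCc2ccccc2)c(OCc2ccccc2)cc1C(=O)OC(=O)c1cc(OCc2ccccc2)c(OCc2ccccc2)cc1OC
F9 | step 3 | 2,4-dimethoxybenzene-1,3,5-triol | COc1c(O)cc(O)c(OC)c1O
F10 | step 2 | 1,2,4-trimethoxy-1,3-bis(trimethylsilyloxy)buta-1,3-diene | COC=C(O[Si](C)(C)C)C(OC)=C(OC)O[Si](C)(C)C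
A1 | alternative 1 | 1-[2,4-bis(benzyloxy)-6-hydroxy-3,5-dimethoxyphenyl]ethan-1-one | CC(=O)c1c(O)c(OC)c(OCc2ccccc2)c(OC)c1OCc1ccccc1
A2 | alternative 1 | 4,5-bis(benzyloxy)-2-methoxybenzaldehyde | COc1cc(OCc2ccccc2)c(OCc2ccccc2)cc1C=O
A3 | alternative 1 | (E)-1-[2,4-bis(benzyloxy)-6-hydroxy-3,5-dimethoxyphenyl]-3-[4,5-bis(benzyloxy)-2-methoxyphenyl]prop-2-en-1-one | COc1cc(OCc2ccccc2)c(OCc2ccccc2)cc1/C=C/C(=O)c1c(O)c(OC)c(OCc2ccccc2)c(OC)c1OCc1ccccc1
A4 | alternative 1 | 5,7-bis(benzyloxy)-2-[4,5-bis(benzyloxy)-2-methoxyphenyl]-3-hydroxy-6,8-dimethoxy-4H-chromen-4-one | COc1cc(OCc2ccccc2)c(OCc2ccccc2)cc1-c1oc2c(OC)c(OCc3ccccc3)c(OC)c(OCc3ccccc3)c2c(=O)c1O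
A5 | alternative 2 | 3,5-bis(benzyloxy)-2,4-dimethoxyphenol | COc1c(O)cc(OCc2ccccc2)c(OC)c1OCc1ccccc1
A6 | alternative 2 | (E)-3-[4,5-bis(benzyloxy)-2-methoxyphenyl]-3-[3,5-bis(benzyloxy)-2,4-dimethoxyphenoxy]-2-methoxyprop-2-enoic acid | OC(=O)/C(OC)=C(/c1cc(OCc2ccccc2)c(OCc2ccccc2)cc1OC)Oc1cc(OCc2ccccc2)c(OC)c(OCc2ccccc2)c1OC
A7 | alternative 3 | 3,5-bis(benzyloxy)-4,6-dimethoxy-2-(trimethylsilyl)phenyl trifluoromethanesulfonate | C[Si](C)(C)c1c(OCc2ccccc2)c(OC)c(OCc2ccccc2)c(OC)c1OS(=O)(=O)C(F)(F)F
A8 | alternative 3 | 3-[4,5-bis(benzyloxy)-2-methoxyphenyl]prop-2-ynoic acid | COc1cc(OCc2ccccc2)c(OCc2ccccc2)cc1C#CC(=O)O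
A9 | alternative 3 | 5,7-bis(benzyloxy)-2-[4,5-bis(benzyloxy)-2-methoxyphenyl]-6,8-dimethoxy-4H-chromen-4-one | COc1cc(OCc2ccccc2)c(OCc2ccccc2)cc1-c1cc(=O)c2c(OCc3ccccc3)c(OC)c(OCc3ccccc3)c(OC)c2o1
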